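The target does not stay as it is made: the enzyme forms it from the substrate in a one-way step, and it then passes to and fro with its isomer, so the yield asked for is a share of a pair.

substrate 17 mM (fed, over 1.0 min); enzyme 0.097 µM; time 50 min; the fed solution adds 0.25 times the starting volume

    substrate + enzyme → target + enzyme, rate k1*[substrate]*[enzyme]/(1 + ([substrate]/Km1) + ([substrate]/Ksi1)^2) (Km1 = 0.68 mM, Ksi1 = 14 mM, k1 = 4.7 × 10⁶ L mol⁻¹ s⁻¹)
    target ⇌ isomer of the product (K2 = 1.2, k2 = 0.0044 s⁻¹)

* which holds at 50 min: what has brought the reaction to rest, or that it has not come to rest (forward and back rates have come level / all of the substrate has reacted / it is still moving)
* the target standing at 50 min, as a percentage of the substrate charged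
* the isomer of the product standing at 50 min, as a percentage of the substrate charged

- charges are per starting volume, the dose included; the dosed solution carries all of it
- the reaction counts as stopped when no species that holds the substrate changes by six tenths of a point or more over the second half of the time
- run time (flask): 50 min

The first link is the capacity of the enzyme. Well above Km the rate law flattens to the rate constant times c(enzyme) times Km, here 0.310 mM s⁻¹, and the feed brings 0.283 mM s⁻¹, so this capacity is faster than the feed. At that rate the charge takes about 54.8 s of turnover.

The next link is the pair. Its relaxation half-life, both directions together, is 1.43 min, far shorter than the 50 min allowed, so the pair comes under thermodynamic control. The symmetric pair is the zero of the scale: an equilibrium constant of one gives target 50.0%. The constant here, 1.2, tips the pair towards the isomer of the product, and one over one plus the constant gives 45.5%, the balance share of target, which is 4.5 percentage points below the symmetric mark. No concentration enters this share.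

The weak link is the flat rate, which drops the squared inhibition term. At the whole charge the full law gives 0.282 mM s⁻¹, lower than the flat value, so the turnover time grows to 60.3 s. Even added to the 1.0 min of dosing, it is short against 50 min. This reckoning therefore commits to a flask at rest because the one-way step has used up the substrate, with target at 45.5% and the isomer of the product at 54.5%.

The forecast gives the same shares, 45.5% and 54.5%, but names forward and back rates have come level, holding that “that balance is what finally holds the mixture still”, and on that point it differs from this reckoning.

The simulation gives all of the substrate has reacted: at 50.0 min the flask holds substrate 0%, target 45.5% and the isomer of the product 54.5%. The neighbouring flask is charged with 6.8 mM of substrate, dosed over the same 1.0 min. The full law at that charge, taken whole, gives 0.276 mM s⁻¹, so the neighbouring flask needs about 24.6 s of turnover; added to the dosing this makes 84.6 s, short against 50 min, and the balance share stays 45.5%. At 50.0 min the neighbouring flask holds substrate 0%, the isomer of the product 54.5% and target 45.5%.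

(The constants used here come from no measurement; what happens was integrated by code.)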